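Numbering follows the isoflavan convention: O1, C2, C3, C4 and C4a–C8a for the chroman, primed locants for ring B, and the same locants for the second, identical half.

## Analysis of the target

- Target 18 is a C2-symmetric dimer of an isoflavan. Each half is a (3R)-7-hydroxychroman (ring A fused to the pyran ring) that carries a 3'-hydroxy-2'-methoxyphenyl ring B at C3. The two rings B are joined by a diaryl ether oxygen between their C4' atoms.
- The only stereocentres are the two C3 atoms. They are constitutionally equivalent, both R, and far apart across the ether bridge, so neither can direct the other. Each must be set by a reagent, and a lapse at one site gives the meso diastereomer.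
- C3 is a tertiary all-carbon centre bearing ring B, C2 (the OCH2 group) and C4 (the benzylic CH2 of ring A). Its hydrogen is benzylic, so any intermediate with a carbonyl group or a cation at C2 makes it epimerisable.
- The sensitive groups are four phenols: two resorcinol-type at C7 and two at C3' inside an electron-rich, contiguously trioxygenated ring B. The two C2' methyl ethers must survive, which rules out a final Lewis-acid ether cleavage and points to hydrogenolysable protection.
- The difficulties are the 1',2',3',4' substitution of ring B with three different oxygen functions, a diaryl ether flanked on both sides by oxygen substituents, and two remote stereocentres that need the same sense.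
- The strategy rests on this feature: in each pyran ring the unit O1–C8a–C4a–C4 is an ortho-quinone methide of ring A in disguise, and the remaining pair C3–C2 is an arylacetaldehyde attached to ring B. C3 is then the α-carbon of an aldehyde and can be controlled through a chiral enamine, and the symmetry allows both pyran rings to be made in one operation.

## Retrosynthetic reasoning

**18 from 17.** The four phenols are traced back to benzyl ethers in 17. One hydrogenolysis frees all of them under neutral conditions and leaves the methyl ethers, the diaryl ether and C3 alone.

**17 from 16.** Each C2 methylene is traced back to a lactol carbon in 16. C2 at the aldehyde oxidation level is what an aldehyde-based ring construction delivers, and an ionic reduction removes the anomeric hydroxyl without touching another bond.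

**16 from 11 and two molecules of 15.** This is the central cut: in both pyran rings the bonds C3–C4 and O1–C2 are broken.
- Cutting here turns C3 into the nucleophilic α-carbon of the bis(arylacetaldehyde) 11 and C4 into the electrophilic methylene of the ortho-quinone methide 15, which is released in the flask from the sulfone 14.
- Other cuts of the pyran ring (O1–C2 etherification, C4–C4a arylation) would need C3 set beforehand by a separate method.
- Four skeletal bonds, two rings and both stereocentres come from one step, and ring A is bought as a finished aromatic ring at the right oxidation level.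
- The forward reaction must control the enamine face at both sites, beat the self-condensation of 11, and keep the new α-aryl centre from epimerising.

**14 from 13 from 12.** The sulfonyl group replaces the benzylic hydroxyl of the salicyl alcohol 13, which comes from the commercial aldehyde 12 by reduction. The 7-O-benzyl group is already in place in 12.

**11 from 10 from 9.** The aldehyde carbon of each arm (the future C2) is cut from the benzylic carbon (the future C3). Going forward, a one-carbon homologation of the bis(benzaldehyde) 9 through the bis(enol ether) 10 unmasks the sensitive arylacetaldehyde only in the last step before the union.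

**9 from 8 from 4 (through 5, 6 and 7).** The two C3'–O bonds are cut. C3' lies between the methoxy group and the ether oxygen, the classical site for directed metalation, so the oxygen is introduced by lithiation, borylation and oxidation. Free aldehydes do not survive an alkyllithium or alkaline peroxide, so they are carried as the dimethyl acetals of 4 and released in the work-up.

**4 from 3 from 1 and 2.** The diaryl ether C4'–O bond is cut last. Making it before the C3' oxygenation means that neither partner has a substituent next to the reacting position, and the formyl group para to fluorine in 2 activates the substitution. Both rings are then oxygenated in a single operation.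

## Alternatives that were turned down

**Alternative 1:** late double oxygenation at C3'.
- Disconnection: the two C3'–O bonds, cut at the very end. The precursor is the finished chiral dimer A1, which lacks the 3'-hydroxyls and has silyl-protected C7 phenols.
- Key step: n-BuLi/TMEDA double lithiation of A1, B(OMe)3, then H2O2/NaOH, giving the bis(7-O-triisopropylsilyl) ether A2 of the target.
- For: C3'–H is a textbook doubly activated metalation site. Ring B travels through the synthesis without a 3'-O protecting group. The final deprotection is a fluoride treatment.
- Against:
  - The C3 problem is untouched; A1 still needs its stereocentres from some other method.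
  - A1 offers acidic sites that a simple achiral substrate does not. C8–H lies between O1 and the silyloxy group and is a second doubly activated position, held back only by the size of the silyl group. C3–H is benzylic and ortho to the C2' methoxy group, and its removal would destroy the stereocentre. Metalated aryl silyl ethers are prone to oxygen-to-carbon silyl shifts.
  - A two-fold metalation on the most advanced intermediate puts all the material at risk.
- Comparison: the chosen route uses the same C–O bond formation, but at step 3 on the achiral 4, which has one doubly activated position per ring, no stereocentre and no silyl ether. Alternative 1 is stronger in protecting-group economy on ring B. The chosen strategy offers the same reaction at a stage where failure is cheap.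

**Alternative 2:** copper hydride hydroboration of a bis(1,1-disubstituted alkene).
- Disconnection: the C3–H and C2–B bonds of each half. The precursor is the bis(alkene) A3, in which each C3 is an sp2 carbon bearing ring B, a methylene group (C2) and the ring A benzyl group.
- Key step: CuCl/NaOt-Bu/DTBM-SEGPHOS with pinacolborane A4. The ligated copper hydride adds across each alkene with copper at the terminal carbon, and the borane turns the alkylcopper into the primary boronate A5 and returns the hydride.
- For: the stereocentre is set by the catalyst and, once formed, is flanked by two methylene groups with no carbonyl, so it cannot epimerise. A3 is robust. Oxidation of the C–B bond and etherification are reliable.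
- Against:
  - The catalyst must tell ring B (twisted by its ortho methoxy group) from a benzyl group, two flat substituents of similar size.
  - The key step forms no skeletal bond and closes no ring. The skeleton of A3 has to be assembled beforehand, and three operations per half follow (C–B oxidation, removal of the ring A phenol protecting group, etherification).
  - Ring A needs two orthogonal protecting groups.
- Comparison: alternative 2 is stronger on the configurational stability of C3 after the key step. The chosen strategy offers convergence in its place: two simple fragments give both rings, four skeletal bonds and both stereocentres at once, in fewer steps.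

**Alternative 3:** ring A grown from a methyl ketone and an acrylate.
- Disconnection: C4a–C5, C7–C8 and O1–C8a in each half. The precursor is the bis(methyl ketone) A6, whose C3 centres are already in place and carry a protected hydroxymethyl group (C2) and a 3-oxobutyl chain (C4, C4a, C8a, C8).
- Key step: t-BuOK and ethyl acrylate A7. Michael addition at C4a and Claisen cyclisation at C8 build each cyclohexane-1,3-dione, and acid work-up condenses the C2 hydroxyl with the dione to close each pyran ring, giving the bis(hexahydrochromenone) A8.
- For: four rings are formed in one flask. No arylacetaldehyde and no quinone methide are handled.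
- Against:
  - The stereocentres must exist before the key step, so a separate asymmetric method is still needed.
  - The Michael addition has to occur at the methylene and the Claisen step at the methyl group of the same ketone, with over-alkylation and acrylate polymerisation in competition.
  - Ring A emerges as a vinylogous ester at the cyclohexenone level. A two-fold dehydrogenation to the C7 phenol is then needed in the presence of benzyl ethers and an electron-rich ring B.
  - It builds a resorcinol ring that can be bought.
- Comparison: alternative 3 is stronger in the number of rings closed in the key step (four against two). The chosen strategy offers ring A at the correct oxidation level from a commercial aromatic compound and sets C3 in the same step that closes the ring.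

Key step: step 9

Remark on the chemistry (assumption): the enamines of 11 are taken to follow the usual steric-shielding model of diarylprolinol silyl ethers (E-enamine, anti conformer, attack opposite the diaryl(silyloxy)methyl group). On this model, checked against the known sense of enamine α-functionalisation, the (R)-catalyst leads to 3R. The antipode would be used if a one-armed model reaction showed the opposite sense.

## Route

Step 1
Reactants: 1 4-hydroxy-2-methoxybenzaldehyde; 2 4-fluoro-2-methoxybenzaldehyde
Product: 3 4,4'-oxybis(2-methoxybenzaldehyde)
Conditions: K2CO3 (1.5 equiv), DMF, 120 °C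
Reagents that add atoms: none
Why: Nucleophilic aromatic substitution (addition–elimination) of the phenoxide of 1 on the fluoride of 2, which is activated by the para formyl group; neither reacting position has an ortho substituent, so the diaryl ether should form cleanly.

Step 2
Reactants: 3 4,4'-oxybis(2-methoxybenzaldehyde)
Product: 4 4,4'-oxybis[1-(dimethoxymethyl)-2-methoxybenzene]
Conditions: HC(OMe)3, MeOH, cat. p-TsOH·H2O, rt; Et3N quench
Reagents that add atoms: trimethyl orthoformate, COC(OC)OC
Why: Acid-catalysed acetalisation driven by the orthoformate as water scavenger; the dimethyl acetals make both formyl groups inert to the alkyllithium and the alkaline peroxide of step 3.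

Step 3
Reactants: 4 4,4'-oxybis[1-(dimethoxymethyl)-2-methoxybenzene]
Product: 8 4,4'-oxybis(3-hydroxy-2-methoxybenzaldehyde), via 3,3'-dilithio bis(acetal) 5 (not isolated), via 3,3'-bis(dimethoxyboryl) bis(acetal) 6 (not isolated), via 3,3'-dihydroxy bis(acetal) 7 (not isolated)
Conditions: n-BuLi (2.6 equiv), TMEDA, THF, −20 → 0 °C; B(OMe)3, −78 °C → rt; 30% H2O2, aq NaOH, 0 °C; Na2SO3; then 2 M HCl, THF, rt
Reagents that add atoms: hydrogen peroxide, OO; water, O
Why: Directed ortho-metalation: on each ring the C–H between the methoxy group and the ether oxygen is acidified and coordinated from both sides, so it should be lithiated in preference to the positions with a single oxygen neighbour; the aryllithium is borylated and the C–B bond is oxidised in place (boron-to-oxygen 1,2-shift) while the acetals keep the aldehydes away from peroxide, and the final acid wash releases them.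

Step 4
Reactants: 8 4,4'-oxybis(3-hydroxy-2-methoxybenzaldehyde)
Product: 9 4,4'-oxybis[3-(benzyloxy)-2-methoxybenzaldehyde]
Conditions: BnBr (2.5 equiv), K2CO3, DMF, 50 °C
Reagents that add atoms: benzyl bromide, BrCc1ccccc1
Why: Williamson ether synthesis (SN2) on the two phenoxides, the only acidic sites in 8; the benzyl ethers are chosen because they come off at the end without endangering the methyl ethers.

Step 5
Reactants: 9 4,4'-oxybis[3-(benzyloxy)-2-methoxybenzaldehyde]
Product: 10 1,1'-oxybis[2-(benzyloxy)-3-methoxy-4-(2-methoxyethenyl)benzene] (E/Z mixture at both alkenes)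
Conditions: Ph3P(CH2OMe)Cl (3 equiv), KOt-Bu (3 equiv), THF, 0 °C → rt
Reagents that add atoms: (methoxymethyl)triphenylphosphonium chloride, COC[P+](c1ccccc1)(c1ccccc1)c1ccccc1.[Cl-]
Why: Wittig methoxymethylenation of both aldehydes; the alkene geometry does not matter because both isomers hydrolyse to the same aldehyde.

Step 6
Reactants: 10 bis(enol ether)
Product: 11 2,2'-[oxybis(3-(benzyloxy)-2-methoxy-4,1-phenylene)]diacetaldehyde
Conditions: 2 M aq HCl, THF, 40 °C, argon; crude product used at once
Reagents that add atoms: water, O
Why: Acid hydrolysis of the enol ethers (protonation at carbon, addition of water, loss of methanol) should give the homologated aldehydes; benzyl ethers and the diaryl ether are inert to dilute acid.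

Step 7
Reactants: 12 4-(benzyloxy)-2-hydroxybenzaldehyde
Product: 13 5-(benzyloxy)-2-(hydroxymethyl)phenol
Conditions: NaBH4, MeOH, 0 °C
Reagents that add atoms: none
Why: Hydride reduction of the aldehyde to the salicyl alcohol; nothing else in 12 is reducible under these conditions.

Step 8
Reactants: 13 5-(benzyloxy)-2-(hydroxymethyl)phenol
Product: 14 5-(benzyloxy)-2-[(4-methylphenyl)sulfonylmethyl]phenol
Conditions: p-TolSO2Na (1.5 equiv), 1 M aq HCl, CH2Cl2, 0 °C → rt
Reagents that add atoms: sodium p-toluenesulfinate, Cc1ccc(S(=O)[O-])cc1.[Na+]
Why: Acid-promoted substitution of the benzylic hydroxyl through a cation stabilised by the ortho hydroxyl and the para benzyloxy group, captured at sulfur by the sulfinic acid (SN1-type sulfone formation); the excess of the soft sulfur nucleophile should outrun alkylation of the electron-rich ring.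

Step 9
Reactants: 11 bis(arylacetaldehyde); 14 5-(benzyloxy)-2-[(4-methylphenyl)sulfonylmethyl]phenol (2.5 equiv)
Product: 16 3,3'-[oxybis(3-(benzyloxy)-2-methoxy-4,1-phenylene)]bis[7-(benzyloxy)chroman-2-ol] (3R at both C3; both C2 as anomeric mixtures), via ortho-quinone methide 15 (not isolated)
Conditions: (R)-α,α-diphenylprolinol trimethylsilyl ether (40 mol %), Na2CO3 (3 equiv), CH2Cl2, 0 °C → rt
Reagents that add atoms: none
Why: The carbonate deprotonates the phenol of 14 and the phenoxide expels sulfinate in a 1,4-elimination to give 15, which lives longer because the benzyloxy group is para to the methide carbon. Each aldehyde of 11 condenses with the (R)-amine to an E-configured, aryl-conjugated enamine, one face of which is screened by the diphenyl(silyloxy)methyl group. The enamine carbon (C3) adds to the methide CH2 (C4) from the open face and the resulting phenoxide closes onto the iminium carbon (C2); each pyran ring closes in this 6-exo-trig mode, and the whole is a formal inverse-electron-demand hetero-Diels–Alder reaction. The water set free on enamine formation hydrolyses the cyclic N,O-aminal to the lactol and returns the catalyst. The closest known reaction type is the diarylprolinol silyl ether-catalysed formal [4+2] reaction of aldehyde enamines with ortho-quinone methides released from 2-(sulfonylmethyl)phenols, which gives chroman-2-ols; arylacetaldehydes are a demanding member of that class. Each C3 is set by the catalyst alone through the enamine face, the (R)-catalyst giving 3R, while C2 forms as an anomeric mixture and is removed in step 10. The step needs cross-reaction to beat aldol self-condensation, which the excess of the highly electrophilic 15 and the fast enamine formation of an arylacetaldehyde should secure, and it needs C3 to hold, which the closed lactol and the slow enamine formation of the α-branched product with the hindered amine should secure. Because the two sites react independently, most of the wrong-sense events end up in the meso diastereomer and not in the enantiomer, so the enantiomeric purity of the C2-symmetric product should exceed that of a single event.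

Step 10
Reactants: 16 bis(lactol)
Product: 17 3,3'-[oxybis(3-(benzyloxy)-2-methoxy-4,1-phenylene)]bis[(3R)-7-(benzyloxy)chromane]
Conditions: Et3SiH (8 equiv), BF3·OEt2 (3 equiv), CH2Cl2, −78 → −40 °C
Reagents that add atoms: none
Why: Ionic reduction of a lactol: the Lewis acid ionises the anomeric hydroxyl to a cyclic oxocarbenium ion, which the silane reduces to the C2 methylene; low temperature and a large excess of silane should make hydride capture faster than loss of the C3 proton, so C3 should stay 3R, and benzyl ethers tolerate the conditions.

Step 11
Reactants: 17 tetra-O-benzyl bis(isoflavan)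
Product: 18 3,3'-[oxybis(3-hydroxy-2-methoxy-4,1-phenylene)]bis[(3R)-chroman-7-ol] (the target)
Conditions: H2 (1 atm), 10% Pd/C, EtOAc/MeOH, rt
Reagents that add atoms: none
Why: Catalytic hydrogenolysis of the four benzylic C–O bonds; the methyl ethers, the diaryl ether and the chroman C–O bonds are not benzylic at the carbon that carries oxygen and should remain, and C3 is not touched.

## Compound list

1 | 4-hydroxy-2-methoxybenzaldehyde | COc1cc(O)ccc1C=O | starting material
2 | 4-fluoro-2-methoxybenzaldehyde | COc1cc(F)ccc1C=O | starting material
3 | 4,4'-oxybis(2-methoxybenzaldehyde) | COc1cc(Oc2ccc(C=O)c(OC)c2)ccc1C=O | intermediate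
4 | 4,4'-oxybis[1-(dimethoxymethyl)-2-methoxybenzene] | COc1cc(Oc2ccc(C(OC)OC)c(OC)c2)ccc1C(OC)OC | intermediate
5 | 3,3'-dilithio derivative of 4, lithium on the carbon between OMe and the ether oxygen of each ring (formed in the flask) | [Li]c1c(OC)c(C(OC)OC)ccc1Oc1ccc(C(OC)OC)c(OC)c1[Li] | intermediate
6 | 3,3'-bis(dimethoxyboryl) derivative of 4 (formed in the flask) | COB(OC)c1c(OC)c(C(OC)OC)ccc1Oc1ccc(C(OC)OC)c(OC)c1B(OC)OC | intermediate
7 | 6,6'-oxybis[3-(dimethoxymethyl)-2-methoxyphenol] (formed in the flask) | COc1c(C(OC)OC)ccc(Oc2ccc(C(OC)OC)c(OC)c2O)c1O | intermediate
8 | 4,4'-oxybis(3-hydroxy-2-methoxybenzaldehyde) | COc1c(C=O)ccc(Oc2ccc(C=O)c(OC)c2O)c1O | intermediate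
9 | 4,4'-oxybis[3-(benzyloxy)-2-methoxybenzaldehyde] | COc1c(C=O)ccc(Oc2ccc(C=O)c(OC)c2OCc2ccccc2)c1OCc1ccccc1 | intermediate
10 | 1,1'-oxybis[2-(benzyloxy)-3-methoxy-4-(2-methoxyethenyl)benzene], E/Z mixture at both alkenes | COC=Cc1ccc(Oc2ccc(C=COC)c(OC)c2OCc2ccccc2)c(OCc2ccccc2)c1OC | intermediate
11 | 2,2'-[oxybis(3-(benzyloxy)-2-methoxy-4,1-phenylene)]diacetaldehyde | COc1c(CC=O)ccc(Oc2ccc(CC=O)c(OC)c2OCc2ccccc2)c1OCc1ccccc1 | intermediate
12 | 4-(benzyloxy)-2-hydroxybenzaldehyde | O=Cc1ccc(OCc2ccccc2)cc1O | starting material
13 | 5-(benzyloxy)-2-(hydroxymethyl)phenol | OCc1ccc(OCc2ccccc2)cc1O | intermediate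
14 | 5-(benzyloxy)-2-[(4-methylphenyl)sulfonylmethyl]phenol | Cc1ccc(S(=O)(=O)Cc2ccc(OCc3ccccc3)cc2O)cc1 | intermediate
15 | 3-(benzyloxy)-6-methylidenecyclohexa-2,4-dien-1-one, the ortho-quinone methide (formed in the flask) | C=C1C=CC(OCc2ccccc2)=CC1=O | intermediate
16 | 3,3'-[oxybis(3-(benzyloxy)-2-methoxy-4,1-phenylene)]bis[7-(benzyloxy)chroman-2-ol], 3R at both C3, both C2 as anomeric mixtures | COc1c([C@@H]2C(O)Oc3cc(OCc4ccccc4)ccc3C2)ccc(Oc2ccc([C@@H]3C(O)Oc4cc(OCc5ccccc5)ccc4C3)c(OC)c2OCc2ccccc2)c1OCc1ccccc1 | intermediate
17 | 3,3'-[oxybis(3-(benzyloxy)-2-methoxy-4,1-phenylene)]bis[(3R)-7-(benzyloxy)chromane] | COc1c([C@@H]2COc3cc(OCc4ccccc4)ccc3C2)ccc(Oc2ccc([C@@H]3COc4cc(OCc5ccccc5)ccc4C3)c(OC)c2OCc2ccccc2)c1OCc1ccccc1 | intermediate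
18 | 3,3'-[oxybis(3-hydroxy-2-methoxy-4,1-phenylene)]bis[(3R)-chroman-7-ol], CNP0116832.1 | COc1c([C@@H]2COc3cc(O)ccc3C2)ccc(Oc2ccc([C@@H]3COc4cc(O)ccc4C3)c(OC)c2O)c1O | target

## Step count and risk

Total step count: 11 (six to the dialdehyde 11, two to the sulfone 14, three from the union to the target).
Longest linear sequence: 9 steps (steps 1–6, then 9–11).

Least certain steps:

**Step 9 (key step).**
- What may go wrong:
  - Erosion of the C3 configuration by re-enolisation of the open hydroxy-aldehyde form, since α-aryl aldehydes are unusually acidic and amine and carbonate are both present.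
  - Aldol self-condensation of 11.
  - Self-alkylation of 15 on its own electron-rich ring.
  - Capture of the amine catalyst by 15.
  - A meso by-product that may be hard to separate by ordinary chromatography because the two centres are remote; crystallisation or a chiral stationary phase may be needed.
- Fallback, setting out from 11 and coming back at 17:
  - Oxidation of 11 (NaClO2, NaH2PO4, 2-methyl-2-butene, t-BuOH/H2O) gives the bis(arylacetic acid) F1.
  - Perkin condensation of F1 with two equivalents of 12 (Ac2O, Et3N, 120 °C) gives the bis(7-benzyloxy-3-arylcoumarin) F2.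
  - i-Bu2AlH (CH2Cl2, −78 → 0 °C) opens each lactone to the Z-configured allylic alcohol phenol F3.
  - Mitsunobu etherification (PPh3, DIAD, THF) closes the bis(2H-chromene) F4.
  - Asymmetric hydrogenation of the two C3=C4 bonds with a cationic iridium phosphine–oxazoline catalyst, [Ir(cod)(tBu-PHOX)][B(3,5-(CF3)2C6H3)4] (H2 50 bar, CH2Cl2), gives 17. The ligand antipode is fixed on a one-armed model.
  - C3 is then set by hydrogen delivery to an alkene, with no carbonyl group next to it at any time.

**Step 3.**
- What may go wrong: incomplete second lithiation, or metalation at a position with only one oxygen neighbour. The methyl of the C2 methoxy group is pushed toward the target C–H by the adjacent acetal, which would give mono-hydroxylated or regioisomeric material.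
- Fallback, setting out from 2 and coming back at 9:
  - 2 is converted into its dimethyl acetal F5 (HC(OMe)3, MeOH, cat. p-TsOH).
  - A single lithiation between fluorine and methoxy (n-BuLi, THF, −78 °C, below the temperature at which LiF is lost), B(OMe)3, alkaline H2O2 and an acid wash give 4-fluoro-3-hydroxy-2-methoxybenzaldehyde F6.
  - Benzylation (BnBr, K2CO3, DMF) gives 3-(benzyloxy)-4-fluoro-2-methoxybenzaldehyde F7.
  - Half of F7 is turned into 3-(benzyloxy)-4-hydroxy-2-methoxybenzaldehyde F8 with NaH and 2-(methylsulfonyl)ethanol in DMF, a hydroxide equivalent that replaces fluoride and then loses methyl vinyl sulfone.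
  - Substitution of the fluoride of the remaining F7 by the phenoxide of F8 (K2CO3, DMSO, 130 °C) gives 9.
  - The metalation is then a single event at a more acidic site. The price is a diaryl ether formation hindered on both sides.

**Step 10.**
- What may go wrong: loss of C3 configuration when the oxocarbenium ion sheds its C3 proton to a 3-aryl-4H-chromene that is re-protonated and reduced from either face, and capture of the cation by an electron-rich ring.
- Fallback, setting out from 16 and coming back at 17:
  - NaBH4 (MeOH/THF, 0 °C; it can be added directly to the crude mixture of step 9) reduces the open hydroxy-aldehyde form to the (R,R)-bis(phenol primary alcohol) F9.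
  - Mitsunobu etherification (PPh3, DIAD, THF, high dilution) closes each O1–C2 bond by SN2 at the primary carbon.
  - No cation is formed at C2, and C3 sits between two methylene groups throughout.

**Step 6.**
- What may go wrong: aldol self-condensation and air oxidation of the arylacetaldehyde while it is exposed to aqueous acid.
- Fallback, setting out from 9 and coming back at 11:
  - Wittig methylenation (Ph3PCH3Br, KOt-Bu, THF) gives the bis(styrene) F10.
  - Hydroboration–oxidation (9-BBN, THF; then H2O2, NaOH) gives the bis(2-arylethanol) F11.
  - Dess–Martin periodinane (NaHCO3, CH2Cl2, 0 °C) gives 11 under non-aqueous, non-acidic conditions just before the union.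

## Further compounds

F1 | step 9 | 2,2'-[oxybis(3-(benzyloxy)-2-methoxy-4,1-phenylene)]diacetic acid | COc1c(CC(=O)O)ccc(Oc2ccc(CC(=O)O)c(OC)c2OCc2ccccc2)c1OCc1ccccc1
F2 | step 9 | 3,3'-[oxybis(3-(benzyloxy)-2-methoxy-4,1-phenylene)]bis[7-(benzyloxy)-2H-chromen-2-one] | COc1c(C2=Cc3ccc(OCc4ccccc4)cc3OC2=O)ccc(Oc2ccc(C3=Cc4ccc(OCc5ccccc5)cc4OC3=O)c(OC)c2OCc2ccccc2)c1OCc1ccccc1
F3 | step 9 | bis[(Z)-3-(4-(benzyloxy)-2-hydroxyphenyl)-2-arylprop-2-en-1-ol] of the 3'-O-benzyl diaryl ether core | COc1c(/C(CO)=C/c2ccc(OCc3ccccc3)cc2O)ccc(Oc2ccc(/C(CO)=C/c3ccc(OCc4ccccc4)cc3O)c(OC)c2OCc2ccccc2)c1OCc1ccccc1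
F4 | step 9 | 3,3'-[oxybis(3-(benzyloxy)-2-methoxy-4,1-phenylene)]bis[7-(benzyloxy)-2H-chromene] | COc1c(C2=Cc3ccc(OCc4ccccc4)cc3OC2)ccc(Oc2ccc(C3=Cc4ccc(OCc5ccccc5)cc4OC3)c(OC)c2OCc2ccccc2)c1OCc1ccccc1
F5 | step 3 | 1-(dimethoxymethyl)-4-fluoro-2-methoxybenzene | COc1cc(F)ccc1C(OC)OC
F6 | step 3 | 4-fluoro-3-hydroxy-2-methoxybenzaldehyde | COc1c(O)c(F)ccc1C=O
F7 | step 3 | 3-(benzyloxy)-4-fluoro-2-methoxybenzaldehyde | COc1c(OCc2ccccc2)c(F)ccc1C=O
F8 | step 3 | 3-(benzyloxy)-4-hydroxy-2-methoxybenzaldehyde | COc1c(OCc2ccccc2)c(O)ccc1C=O
F9 | step 10 | (R,R)-bis[3-(4-(benzyloxy)-2-hydroxyphenyl)-2-arylpropan-1-ol] of the 3'-O-benzyl diaryl ether core | COc1c([C@H](CO)Cc2ccc(OCc3ccccc3)cc2O)ccc(Oc2ccc([C@H](CO)Cc3ccc(OCc4ccccc4)cc3O)c(OC)c2OCc2ccccc2)c1OCc1ccccc1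
F10 | step 6 | 1,1'-oxybis[2-(benzyloxy)-4-ethenyl-3-methoxybenzene] | C=Cc1ccc(Oc2ccc(C=C)c(OC)c2OCc2ccccc2)c(OCc2ccccc2)c1OC
F11 | step 6 | 2,2'-[oxybis(3-(benzyloxy)-2-methoxy-4,1-phenylene)]diethanol | OCCc1ccc(Oc2ccc(CCO)c(OC)c2OCc2ccccc2)c(OCc2ccccc2)c1OC
A1 | alternative 1 | (3R,3''R)-bis(isoflavan) without the 3'-hydroxyls, as its 7-O-triisopropylsilyl ethers | COc1cc(Oc2ccc([C@@H]3COc4cc(O[Si](C(C)C)(C(C)C)C(C)C)ccc4C3)c(OC)c2)ccc1[C@@H]1COc2cc(O[Si](C(C)C)(C(C)C)C(C)C)ccc2C1
A2 | alternative 1 | (3R,3''R)-target as its 7-O-triisopropylsilyl ethers | COc1c([C@@H]2COc3cc(O[Si](C(C)C)(C(C)C)C(C)C)ccc3C2)ccc(Oc2ccc([C@@H]3COc4cc(O[Si](C(C)C)(C(C)C)C(C)C)ccc4C3)c(OC)c2O)c1O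
A3 | alternative 2 | bis(1,1-disubstituted alkene) of the 3'-O-benzyl core, ring A carrying benzyl and methoxymethyl ethers | COc1c(C(=C)Cc2ccc(OCc3ccccc3)cc2OCOC)ccc(Oc2ccc(C(=C)Cc3ccc(OCc4ccccc4)cc3OCOC)c(OC)c2OCc2ccccc2)c1OCc1ccccc1
A4 | alternative 2 | pinacolborane | CC1(C)OBOC1(C)C
A5 | alternative 2 | (R,R)-bis(primary pinacol boronate) | COc1c([C@@H](Cc2ccc(OCc3ccccc3)cc2OCOC)CB2OC(C)(C)C(C)(C)O2)ccc(Oc2ccc([C@@H](Cc3ccc(OCc4ccccc4)cc3OCOC)CB3OC(C)(C)C(C)(C)O3)c(OC)c2OCc2ccccc2)c1OCc1ccccc1
A6 | alternative 3 | (R,R)-bis(methyl ketone), each arm a 5-aryl-6-(tert-butyldimethylsilyloxy)hexan-2-one | COc1c([C@H](CO[Si](C)(C)C(C)(C)C)CCC(C)=O)ccc(Oc2ccc([C@H](CO[Si](C)(C)C(C)(C)C)CCC(C)=O)c(OC)c2OCc2ccccc2)c1OCc1ccccc1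
A7 | alternative 3 | ethyl acrylate | C=CC(=O)OCC
A8 | alternative 3 | bis(3-aryl-2,3,4,4a,5,6-hexahydro-7H-chromen-7-one), 3R at both C3, C4a epimers | COc1c([C@@H]2COC3=CC(=O)CCC3C2)ccc(Oc2ccc([C@@H]3COC4=CC(=O)CCC4C3)c(OC)c2OCc2ccccc2)c1OCc1ccccc1
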